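Saturday's run leaves 15% of the electrophile standing at 90.0 s, while Tuesday's, with 2.3 equiv of nucleophile against 1.2 equiv, reads 0% at 60.0 s.

| flask | electrophile | nucleophile | remark | time |
|---|---|---|---|---|
| Saturday's | 0.24 M | 1.2 equiv | run made earlier |  |
| Tuesday's | 0.24 M | 2.3 equiv | run made earlier |  |
| elm | 0.24 M | 0.800 equiv |  | 3.0 min |
| ash | 0.24 M | 1.60 equiv |  | 3.0 min |

| run | time / s | electrophile / % | target / % |
|---|---|---|---|
| Saturday's | 15.0 | 55 | 16 |
| Saturday's | 30.0 | 35 | 10 |
| Saturday's | 50.0 | 25 | 8 |
| Saturday's | 60.0 | 26 | 10 |
| Saturday's | 80.0 | 14 | 10 |
| Saturday's | 90.0 | 15 | 4 |
| Tuesday's | 10.0 | 46 | 28 |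
| Tuesday's | 20.0 | 21 | 34 |
| Tuesday's | 30.0 | 10 | 29 |
| Tuesday's | 50.0 | 6 | 28 |
| Tuesday's | 60.0 | 0 | 28 |
| Tuesday's | 90.0 | 0 | 26 |

(standard deviation of a reading: 2 percentage points)

- percentages count the electrophile that a species holds: one side product counts as two
- the earlier runs were read with a standard deviation of 2 percentage points
- reactions considered so far: electrophile + target -> side product; electrophile + nucleophile <-> acid set free + target; nucleophile + acid set free <-> protonated nucleophile; nucleophile <-> dormant form

- part of the electrophile that has reacted at the end, elm
- part of the electrophile that has reacted at the end, ash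
- what raising the equivalents of nucleophile from its lowest to its highest value here does to the part of the electrophile that has reacted (changes below 5 percentage points count as none) (it rises / no change / it falls)

The scheme under test is this. Electrophile and nucleophile give target and acid set free, target takes a second electrophile to side product, a further nucleophile takes up the acid as protonated nucleophile, and nucleophile also slips reversibly into a dormant form. So electrophile ending in side product costs one nucleophile each, and electrophile left as target costs two.

I carry one number, the bill: equivalents of nucleophile spent per electrophile reacted, which is one plus target over electrophile reacted. Saturday's last reading gives 1.05, and Tuesday's gives 1.26. The reach of a flask is its equivalents divided by its bill.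

A bill of 1 puts elm at 80.0%, short of full, so nucleophile is the limiting reagent there and elm takes Saturday's bill. Going round again gives a reach of 76.4%. Ash starts at 160%, a surplus, so it takes Tuesday's dearer bill, and 1.60 equiv still covers 1.26. I expect ash to finish in 3.0 min, which is longer than Tuesday's 60.0 s. Saturday's has spent 0.890 of its 1.2 equiv, so nucleophile can sit uncounted, and I commit to a little under the reach for elm.

The forecast says 70% for elm, lower than my figure, 98% for ash, and it rises, on the ground that “nucleophile limits conversion to below 80%”.

The flask gives 71.1% for elm and 99.2% for ash; the trend is it rises, by 28 percentage points.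

    electrophile + target → side product (k = 0.440 M⁻¹ s⁻¹)
    electrophile + nucleophile ⇌ acid set free + target (K = 33.0, k = 0.160 M⁻¹ s⁻¹)
    nucleophile + acid set free ⇌ protonated nucleophile, settled at all times (K = 45000 M⁻¹)
    nucleophile ⇌ dormant form (K = 1.50, k = 0.0200 s⁻¹)

In elm as charged, target has a half-life of 0.11 min against 0.38 min for electrophile by the forward step, and at 3.00 min target holds 0.954% beside 70.2% in side product. Elm then still has c(dormant form) = 0.0142 M, and it passes its reach later, standing at 82.9% after 30.0 min with c(acid set free) = 0.00763 M. A further flask like ash but with 0.400 equiv has a reach of 38.2% and gives 37.7%.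

The data were generated by integration with constants of no real substance, noise included.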